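**Plan**
- Retrosynthetic cuts: the O6–acyl bond of the p-coumarate, the C4–C15 bond (methyl onto a C3=C4 enol triflate), the C1–C10 bond of ring A (radical conjugate closure), then the C4–C5 bond (acylation of a ring B vinyllithium with a C1–C4 chain).
- Forward order: ring B is (−)-menthone, dehydrogenated and brominated at C5; the C1–C4 chain is attached at C5; ring A closes at C1–C10; C15 and the ester come last.
- Enabling feature: ring B carries the C10 methyl and the C7 isopropyl 1,4 to each other beside the C6 oxygen (the menthone pattern), and C10 becomes the β-carbon of a C5=C10 enone once C4 is a carbonyl on C5, so a C1 radical on that acyl chain can close ring A onto C10.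
- Stereochemistry: C7 from menthone; C6 by hydride delivery trans to the isopropyl group; C10 and C5 in the radical step, steered by the pseudo-axial C6 silyloxy group.

Key step: step 9

Remark: the C6 silyl ether is assumed to lie pseudo-axial in the cyclohexene precursor (allylic strain with the C5 acyl group), which underlies the facial control claimed in step 9. Eudesmane numbering is used for all ring atoms, and β is the face of the C14 methyl group.

**Step 1**
Reactants: 1 (−)-menthone
Product: 3 trimethyl{[(3R,6S)-3-methyl-6-(propan-2-yl)cyclohex-1-en-1-yl]oxy}silane, via lithium enolate 2 (not isolated)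
Conditions: LiN(iPr)2, THF, −78 °C; Me3SiCl, −78 to 0 °C
Reagents that add atoms: chlorotrimethylsilane, C[Si](C)(C)Cl
Why: Kinetic deprotonation by the hindered amide base at the less substituted α-methylene (not at the isopropyl-bearing methine) and O-silylation give the regiodefined silyl enol ether (kinetic enolate trapping), so both stereocentres of menthone are untouched.

**Step 2**
Reactants: 3 trimethylsilyl enol ether
Product: 4 (S)-piperitone
Conditions: Pd(OAc)2 (1.05 equiv), MeCN, 23 °C
Reagents that add atoms: none
Why: Saegusa–Ito dehydrogenation: the divalent palladium enolate loses the β-hydrogen of the methyl-bearing carbon, which places the double bond between future C5 and C10 under non-basic conditions that leave the enolisable isopropyl-bearing centre (future C7) alone.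

**Step 3**
Reactants: 4 (S)-piperitone
Product: 6 (6S)-2-bromo-3-methyl-6-(propan-2-yl)cyclohex-2-en-1-one, via anti dibromide 5 (not isolated)
Conditions: Br2, CH2Cl2, 0 °C; Et3N, 0 °C
Reagents that add atoms: bromine, BrBr
Why: Addition of bromine across the enone double bond and base-induced loss of HBr through the acidic α-hydrogen (α-halogenation of an enone by addition–elimination) put bromine on future C5, and the short exposure to a weak amine base at 0 °C should not enolise the C7 centre.

**Step 4**
Reactants: 6 bromo enone
Product: 7 (1R,6S)-2-bromo-3-methyl-6-(propan-2-yl)cyclohex-2-en-1-ol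
Conditions: LiBH(sBu)3, THF, −78 °C; H2O
Reagents that add atoms: none
Why: 1,2-Reduction of the enone carbonyl by a bulky trialkylborohydride (the β-carbon is fully substituted, so conjugate reduction is shut down), with hydride arriving trans to the neighbouring isopropyl group as in 2-alkylcyclohexanone reductions, sets the carbinol centre (future C6) cis to the isopropyl group.

**Step 5**
Reactants: 7 cis bromo alcohol
Product: 8 tert-butyl{[(1R,6S)-2-bromo-3-methyl-6-(propan-2-yl)cyclohex-2-en-1-yl]oxy}dimethylsilane
Conditions: tBuMe2SiOTf, 2,6-lutidine, CH2Cl2, 0 °C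
Reagents that add atoms: tert-butyldimethylsilyl trifluoromethanesulfonate, CC(C)(C)[Si](C)(C)OS(=O)(=O)C(F)(F)F
Why: Silylation of a hindered secondary allylic alcohol with a silyl triflate and a non-nucleophilic base; the silyl ether survives tBuLi, radical, amide-base and Grignard conditions and later serves as the steric screen of the β face.

**Step 6**
Reactants: 9 4-chlorobutanoyl chloride
Product: 10 4-chloro-N-methoxy-N-methylbutanamide
Conditions: MeNHOMe·HCl, pyridine, CH2Cl2, 0 to 23 °C
Reagents that add atoms: N,O-dimethylhydroxylamine hydrochloride, CNOC.Cl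
Why: Acylation of N,O-dimethylhydroxylamine by the acid chloride (Weinreb amide formation) is far faster than any substitution at the primary alkyl chloride.

**Step 7**
Reactants: 8 bromo silyl ether; 10 4-chloro-N-methoxy-N-methylbutanamide
Product: 13 4-chloro-1-[(5S,6R)-6-(tert-butyldimethylsilyloxy)-2-methyl-5-(propan-2-yl)cyclohex-1-en-1-yl]butan-1-one, via vinyllithium 11 (not isolated), via lithium hemiaminal alkoxide 12 (not isolated)
Conditions: tBuLi (2.1 equiv), Et2O, −78 °C; then 10, −78 to 0 °C; H2O
Reagents that add atoms: none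
Why: Bromine–lithium exchange gives the vinyllithium at C5, whose addition to the N-methoxy-N-methylamide stops at the chelated tetrahedral adduct (Weinreb ketone synthesis), so the C4–C5 bond forms without over-addition and the primary chloride is untouched at low temperature.

**Step 8**
Reactants: 13 chloro ketone
Product: 14 4-iodo-1-[(5S,6R)-6-(tert-butyldimethylsilyloxy)-2-methyl-5-(propan-2-yl)cyclohex-1-en-1-yl]butan-1-one
Conditions: NaI, 2-butanone, 80 °C
Reagents that add atoms: sodium iodide, [Na+].[I-]
Why: Finkelstein halide exchange at the unhindered primary carbon, driven by precipitation of NaCl, gives the iodide needed for fast halogen abstraction.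

**Step 9**
Reactants: 14 iodo enone
Product: 15 6β-(tert-butyldimethylsilyloxy)-15-nor-5α-eudesman-4-one
Conditions: (Me3Si)3SiH (1.3 equiv) and AIBN (0.2 equiv) added by syringe pump over 8 h, PhMe (0.01 M), 90 °C
Reagents that add atoms: none
Why: Radical chain: (Me3Si)3Si• abstracts iodine from C1, the nucleophilic primary C1 radical adds to C10, the β-carbon of the C5=C10–C4=O enone, and the resulting C4-oxo-stabilised C5 radical takes hydrogen from the silane, which carries the chain. The closest known reaction type is the intramolecular Giese addition of ω-haloalkyl enones in which the tether ends on the carbonyl carbon (cyclisation of 4-oxohex-5-enyl radicals). Ring A closes in the 6-endo-trig mode; 5-exo attack at C5 is disfavoured because C5 is the electron-richer α-carbon, is fully substituted, and would leave an unstabilised radical at C10 in a spiro cyclopentanone. C10 is set by the pseudo-axial C6 silyloxy group, which sits on the β face next to the anchoring carbon C5 and forces the tether to arch over the α face, so that C1 bonds from below and C14 ends up β. C5 is set by hydrogen transfer to the α face, away from the now axial C14 methyl and the axial silyloxy group, which gives the trans ring fusion. The step needs cyclisation to win over direct reduction of the C1 radical and over loss of the C6 oxygen: the slow hydrogen donor (Me3Si)3SiH kept at low stationary concentration serves the first, and the absence of a metal enolate at C5 serves the second.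

**Step 10**
Reactants: 15 silyloxy decalone
Product: 17 6β-(tert-butyldimethylsilyloxy)-15-nor-5α-eudesm-3-en-4-yl trifluoromethanesulfonate, via lithium enolate 16 (not isolated)
Conditions: LiN(iPr)2, THF, −78 °C; PhNTf2, −78 to 0 °C
Reagents that add atoms: N-phenylbis(trifluoromethanesulfonimide), O=S(=O)(N(c1ccccc1)S(=O)(=O)C(F)(F)F)C(F)(F)F
Why: Kinetic deprotonation occurs at the C3 methylene rather than at the hindered C5 methine, which keeps the C5 configuration and avoids β-elimination of the C6 silyloxy group, and O-sulfonylation of the enolate with PhNTf2 fixes the C3=C4 double bond (regioselective enol triflate formation).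

**Step 11**
Reactants: 17 enol triflate
Product: 18 6β-(tert-butyldimethylsilyloxy)-5α-eudesm-3-ene
Conditions: MeMgBr, Fe(acac)3 (5 mol %), THF/NMP, −30 to 0 °C
Reagents that add atoms: methylmagnesium bromide, C[Mg]Br
Why: Iron-catalysed Kumada-type cross-coupling of the alkenyl triflate with the methyl Grignard reagent replaces the triflate by C15 without moving the C3=C4 double bond, and the silyl ether tolerates the Grignard reagent at low temperature.

**Step 12**
Reactants: 18 silyl ether
Product: 19 5α-eudesm-3-en-6β-ol
Conditions: Bu4NF, THF, 60 °C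
Reagents that add atoms: none
Why: Fluoride-induced cleavage of the silyl ether (Si–F bond formation) needs warming because the axial C6 oxygen is crowded, and nothing else in the hydrocarbon framework reacts with fluoride.

**Step 13**
Reactants: 20 p-coumaric acid
Product: 22 (E)-3-[4-(tert-butyldimethylsilyloxy)phenyl]prop-2-enoic acid, via silyl ester silyl ether 21 (not isolated)
Conditions: tBuMe2SiCl, imidazole, DMF, 23 °C; then AcOH, THF/H2O, 23 °C
Reagents that add atoms: tert-butyldimethylsilyl chloride, CC(C)(C)[Si](C)(C)Cl
Why: Exhaustive silylation followed by mild aqueous acid hydrolyses only the silyl ester, which is much more labile than the aryl silyl ether, leaving the phenol protected and the acid free (protection of a phenolic acid).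

**Step 14**
Reactants: 19 5α-eudesm-3-en-6β-ol; 22 O-silyl p-coumaric acid
Product: 24 5α-eudesm-3-en-6β-yl (E)-3-[4-(tert-butyldimethylsilyloxy)phenyl]prop-2-enoate, via mixed anhydride 23 (not isolated)
Conditions: 22, 2,4,6-Cl3C6H2COCl, Et3N, PhMe, 23 °C; then 19, DMAP, PhMe, 80 °C
Reagents that add atoms: none
Why: Yamaguchi esterification: the mixed anhydride is attacked by DMAP at the cinnamoyl carbonyl and the resulting acylpyridinium acylates the crowded axial C6 hydroxyl, with the C6 configuration retained because the C6–O bond is not broken.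

**Step 15**
Reactants: 24 silyl-protected ester
Product: 25 5α-eudesm-3-en-6β-yl (E)-3-(4-hydroxyphenyl)prop-2-enoate (CNP0220414.1)
Conditions: Bu4NF, AcOH, THF, 0 °C
Reagents that add atoms: none
Why: An aryl silyl ether is cleaved by buffered fluoride at 0 °C (phenoxide is a good leaving group on silicon), while the hindered cinnamate ester and the E-olefin are unaffected.

**Compound list**
1 | (−)-menthone, (2S,5R)-5-methyl-2-(propan-2-yl)cyclohexan-1-one | C[C@@H]1CC[C@H](C(=O)C1)C(C)C | starting material
2 | lithium (3R,6S)-3-methyl-6-(propan-2-yl)cyclohex-1-en-1-olate (kinetic enolate) | C[C@@H]1CC[C@H](C(O[Li])=C1)C(C)C | intermediate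
3 | trimethyl{[(3R,6S)-3-methyl-6-(propan-2-yl)cyclohex-1-en-1-yl]oxy}silane | C[C@@H]1CC[C@H](C(O[Si](C)(C)C)=C1)C(C)C | intermediate
4 | (S)-piperitone, (6S)-3-methyl-6-(propan-2-yl)cyclohex-2-en-1-one | CC1=CC(=O)[C@H](C(C)C)CC1 | intermediate
5 | (6S)-2,3-dibromo-3-methyl-6-(propan-2-yl)cyclohexan-1-one (anti dibromide, C2/C3 configuration not defined) | CC1(Br)CC[C@@H](C(C)C)C(=O)C1Br | intermediate
6 | (6S)-2-bromo-3-methyl-6-(propan-2-yl)cyclohex-2-en-1-one | CC1=C(Br)C(=O)[C@H](C(C)C)CC1 | intermediate
7 | (1R,6S)-2-bromo-3-methyl-6-(propan-2-yl)cyclohex-2-en-1-ol (OH cis to isopropyl) | CC1=C(Br)[C@H](O)[C@H](C(C)C)CC1 | intermediate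
8 | tert-butyl{[(1R,6S)-2-bromo-3-methyl-6-(propan-2-yl)cyclohex-2-en-1-yl]oxy}dimethylsilane | CC1=C(Br)[C@H](O[Si](C)(C)C(C)(C)C)[C@H](C(C)C)CC1 | intermediate
9 | 4-chlorobutanoyl chloride | O=C(Cl)CCCCl | starting material
10 | 4-chloro-N-methoxy-N-methylbutanamide | CON(C)C(=O)CCCCl | intermediate
11 | [(5S,6R)-6-(tert-butyldimethylsilyloxy)-2-methyl-5-(propan-2-yl)cyclohex-1-en-1-yl]lithium | CC1=C([Li])[C@H](O[Si](C)(C)C(C)(C)C)[C@H](C(C)C)CC1 | intermediate
12 | lithium 4-chloro-1-[(5S,6R)-6-(tert-butyldimethylsilyloxy)-2-methyl-5-(propan-2-yl)cyclohex-1-en-1-yl]-1-[methoxy(methyl)amino]butan-1-olate (carbinol centre not defined) | CC1=C(C(O[Li])(CCCCl)N(C)OC)[C@H](O[Si](C)(C)C(C)(C)C)[C@H](C(C)C)CC1 | intermediate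
13 | 4-chloro-1-[(5S,6R)-6-(tert-butyldimethylsilyloxy)-2-methyl-5-(propan-2-yl)cyclohex-1-en-1-yl]butan-1-one | ClCCCC(=O)C1=C(C)CC[C@@H](C(C)C)[C@H]1O[Si](C)(C)C(C)(C)C | intermediate
14 | 4-iodo-1-[(5S,6R)-6-(tert-butyldimethylsilyloxy)-2-methyl-5-(propan-2-yl)cyclohex-1-en-1-yl]butan-1-one | ICCCC(=O)C1=C(C)CC[C@@H](C(C)C)[C@H]1O[Si](C)(C)C(C)(C)C | intermediate
15 | 6β-(tert-butyldimethylsilyloxy)-15-nor-5α-eudesman-4-one; trans-fused, 10β-methyl, 7β-isopropyl; (5S,6R,7S,10R), the C5 descriptor differing from the target only through the priority of the C4 carbonyl | O=C1CCC[C@]2(C)CC[C@@H](C(C)C)[C@@H](O[Si](C)(C)C(C)(C)C)[C@@H]12 | intermediate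
16 | lithium 6β-(tert-butyldimethylsilyloxy)-15-nor-5α-eudesm-3-en-4-olate | [Li]OC1=CCC[C@]2(C)CC[C@@H](C(C)C)[C@@H](O[Si](C)(C)C(C)(C)C)[C@@H]12 | intermediate
17 | 6β-(tert-butyldimethylsilyloxy)-15-nor-5α-eudesm-3-en-4-yl trifluoromethanesulfonate | FC(F)(F)S(=O)(=O)OC1=CCC[C@]2(C)CC[C@@H](C(C)C)[C@@H](O[Si](C)(C)C(C)(C)C)[C@@H]12 | intermediate
18 | 6β-(tert-butyldimethylsilyloxy)-5α-eudesm-3-ene | CC1=CCC[C@]2(C)CC[C@@H](C(C)C)[C@@H](O[Si](C)(C)C(C)(C)C)[C@@H]12 | intermediate
19 | 5α-eudesm-3-en-6β-ol; (5R,6R,7S,10R), 10β-methyl, 7β-isopropyl | CC1=CCC[C@]2(C)CC[C@@H](C(C)C)[C@@H](O)[C@@H]12 | intermediate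
20 | p-coumaric acid, (E)-3-(4-hydroxyphenyl)prop-2-enoic acid | O=C(O)/C=C/c1ccc(O)cc1 | starting material
21 | tert-butyldimethylsilyl (E)-3-[4-(tert-butyldimethylsilyloxy)phenyl]prop-2-enoate | CC(C)(C)[Si](C)(C)OC(=O)/C=C/c1ccc(O[Si](C)(C)C(C)(C)C)cc1 | intermediate
22 | (E)-3-[4-(tert-butyldimethylsilyloxy)phenyl]prop-2-enoic acid | O=C(O)/C=C/c1ccc(O[Si](C)(C)C(C)(C)C)cc1 | intermediate
23 | (E)-3-[4-(tert-butyldimethylsilyloxy)phenyl]prop-2-enoic 2,4,6-trichlorobenzoic anhydride | O=C(OC(=O)c1c(Cl)cc(Cl)cc1Cl)/C=C/c1ccc(O[Si](C)(C)C(C)(C)C)cc1 | intermediate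
24 | 5α-eudesm-3-en-6β-yl (E)-3-[4-(tert-butyldimethylsilyloxy)phenyl]prop-2-enoate | CC1=CCC[C@]2(C)CC[C@@H](C(C)C)[C@@H](OC(=O)/C=C/c3ccc(O[Si](C)(C)C(C)(C)C)cc3)[C@@H]12 | intermediate
25 | 5α-eudesm-3-en-6β-yl (E)-3-(4-hydroxyphenyl)prop-2-enoate, CNP0220414.1; (5R,6R,7S,10R) | CC1=CCC[C@]2(C)CC[C@@H](C(C)C)[C@@H](OC(=O)/C=C/c3ccc(O)cc3)[C@@H]12 | target

**Step count**
Total: 15 steps (13 in the main line, 1 for amide 10, 1 for acid 22).
Longest linear sequence: 13 steps from (−)-menthone (steps 1–5, 7–12, 14, 15).

**Steps most likely to fail**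

Step 9. Closure of the C1 radical onto the fully substituted C10 may be slower than hydrogen transfer from the silane, so that the chain is merely reduced before ring A forms. The fallback generates the same radical without a fast hydrogen donor and from a different precursor. It sets out from bromide 8: bromine–lithium exchange (tBuLi, Et2O, −78 °C) and addition of vinyllithium 11 to an excess of glutaric anhydride in THF should give 5-[(5S,6R)-6-(tert-butyldimethylsilyloxy)-2-methyl-5-(propan-2-yl)cyclohex-1-en-1-yl]-5-oxopentanoic acid F1. Coupling with N-hydroxyphthalimide (N,N'-diisopropylcarbodiimide, cat. DMAP, CH2Cl2) should give the redox-active 1,3-dioxoisoindolin-2-yl ester F2. Blue-light irradiation with Ru(bpy)3(PF6)2 (cat.), Hantzsch ester and iPr2NEt·HBF4 in CH2Cl2 at 23 °C should effect reductive decarboxylation to the C1 radical in a non-chain process, giving it a longer lifetime for the 6-endo closure. The sequence comes back to the route at ketone 15.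

Step 7. The hindered and basic vinyllithium 11 may deprotonate amide 10 at its α-carbon or add incompletely, instead of acylating cleanly. The fallback replaces amide acylation by carbonyl addition and oxidation. It sets out from bromide 8: vinyllithium 11 is added to 4-chlorobutanal (Et2O, −78 °C, cold quench), which should give 4-chloro-1-[(5S,6R)-6-(tert-butyldimethylsilyloxy)-2-methyl-5-(propan-2-yl)cyclohex-1-en-1-yl]butan-1-ol F3 as a mixture of carbinol epimers that does not matter. Oxidation with Dess–Martin periodinane (NaHCO3, CH2Cl2, 0 °C) comes back to the route at chloro ketone 13.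

Step 14. Acylation of the axial C6 hydroxyl, which is flanked by C5 and C7 and syn-axial to C14, may be so slow that the activated cinnamate is consumed in other ways first. The fallback acylates with a small acid and builds the cinnamate on the molecule. It sets out from alcohol 19: esterification with (diethoxyphosphoryl)acetic acid (DCC, cat. DMAP, CH2Cl2) should give 5α-eudesm-3-en-6β-yl (diethoxyphosphoryl)acetate F4. Horner–Wadsworth–Emmons olefination with 4-(tert-butyldimethylsilyloxy)benzaldehyde (LiCl, DBU, MeCN, 23 °C) should give the E-cinnamate and comes back to the route at ester 24.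

**Further compounds**
F1 | step 9 | 5-[(5S,6R)-6-(tert-butyldimethylsilyloxy)-2-methyl-5-(propan-2-yl)cyclohex-1-en-1-yl]-5-oxopentanoic acid | OC(=O)CCCC(=O)C1=C(C)CC[C@@H](C(C)C)[C@H]1O[Si](C)(C)C(C)(C)C
F2 | step 9 | 1,3-dioxoisoindolin-2-yl 5-[(5S,6R)-6-(tert-butyldimethylsilyloxy)-2-methyl-5-(propan-2-yl)cyclohex-1-en-1-yl]-5-oxopentanoate | O=C(CCCC(=O)C1=C(C)CC[C@@H](C(C)C)[C@H]1O[Si](C)(C)C(C)(C)C)ON1C(=O)c2ccccc2C1=O
F3 | step 7 | 4-chloro-1-[(5S,6R)-6-(tert-butyldimethylsilyloxy)-2-methyl-5-(propan-2-yl)cyclohex-1-en-1-yl]butan-1-ol (carbinol centre not defined) | ClCCCC(O)C1=C(C)CC[C@@H](C(C)C)[C@H]1O[Si](C)(C)C(C)(C)C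
F4 | step 14 | 5α-eudesm-3-en-6β-yl (diethoxyphosphoryl)acetate | CC1=CCC[C@]2(C)CC[C@@H](C(C)C)[C@@H](OC(=O)CP(=O)(OCC)OCC)[C@@H]12
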